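In a one-step world the yield equals the conversion, but the winter run levels off at 72.8% target with 0% starting material in solution, so a second path takes the rest of the charge.

| setting | winter | spring | autumn | flask |
|---|---|---|---|---|
| solid substrate | 0.050 M | 0.20 M | 0.10 M | 0.10 M |
| reagent | 0.12 M | 0.12 M | 0.060 M | 0.120 M |
| remark | run made earlier | run made earlier | run made earlier |  |
| time |  |  |  | 25 h |

| run | time / h | target / % | starting material / % |
|---|---|---|---|
| winter | 2.50 | 12.4 | 8.0 |
| winter | 4.00 | 20.0 | 7.1 |
| winter | 6.00 | 34.6 | 7.8 |
| winter | 10.0 | 57.6 | 10.5 |
| winter | 20.0 | 72.8 | 0 |
| winter | 30.0 | 71.8 | 0 |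
| spring | 5.00 | 6.5 | 0.5 |
| spring | 10.0 | 14.3 | 3.2 |
| spring | 15.0 | 18.2 | 1.9 |
| spring | 20.0 | 27.6 | 4.3 |
| spring | 25.0 | 33.4 | 4.7 |
| spring | 30.0 | 33.2 | 4.8 |
| autumn | 2.50 | 3.7 | 5.2 |
| autumn | 5.00 | 10.7 | 7.5 |
| autumn | 8.00 | 17.3 | 8.2 |
| autumn | 15.0 | 33.9 | 10.2 |
| autumn | 30.0 | 43.4 | 14.4 |

(standard deviation of a reading: 1 percentage point)

- solid substrate is a solid; its amount is given per volume of the solution
- at the start none of the solid substrate is in solution
- starting material means what is dissolved; the solid is not counted in it
- starting material is what solid substrate becomes in solution

- amount of target at 25 h, in percent of the solid substrate charged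
- concentration of starting material in solution at 6.0 h, in percent of saturation
- the change that raises the amount of target at 25 h, in percent of the solid substrate charged most ("none" if none brings more than 2 percentage points) (blue / red / violet / none)
- amount of target at 25 h, in percent of the solid substrate charged, after red

- blue: doubling the solubility of the solid substrate, all else as stated
- red: doubling the amount of reagent, all else as stated
- violet: doubling the dissolution coefficient of the solid substrate, all else as stated

In the winter run, 0.374 of the charge is lost per target. I assume that the lost path takes two reagent, which makes 1.75 reagent spent per target in the winter run. Compare the two rates at one moment: lost per target then grows with the reagent present, and drifts down as reagent is used. Winter's mean reagent of 0.0882 M gives 4.24 L mol⁻¹, the side ratio, lost per target per unit of reagent, a selectivity factor. With the whole charge reacted, I reckon red at about 58.9% target.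

The forecast says 62%, 25% of saturation, and red as best with 74%, since “More reagent lowers dissolved starting material”; that figure stands above mine.

The flask gives 64.5% and 24.0%. The best change is blue, worth 11 percentage points, against 9.2 points for violet, while red moves the target by −6.1 points, to 58.4%.

    starting material + reagent → target (k = 0.140 L mol⁻¹ min⁻¹)
    starting material + 2 reagent → side product (k = 0.610 L² mol⁻² min⁻¹)
    solid substrate ⇌ starting material, rate k3*(cs3 - [starting material]) while solid is left; crystals form when [starting material] > cs3 (solubility = 17.0 mM, k = 0.00570 min⁻¹)

In the flask at 25.0 h, reagent stands at 16% of its charge, a mean of 0.0695 M, so the side ratio gives 77.2% target among the reacted charge, and the flask holds 78.0%. The neighbour with 0.30 M reagent keeps 50% of it, a mean of 0.226 M, which gives 51.1%. That neighbour ends with 51.1% target and 48.9% side product.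

The readings were computed with made-up constants.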